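**Retrosynthetic overview**
1. Target ⇒ hydroxyl-directed 1,3-anti reduction of an epoxy tetraenyl ketone ⇒ Nozaki–Hiyama–Kishi union (side-chain C1'–C2' bond) of ring epoxy aldehyde 13 with tetraenyl iodide 22, itself from a Negishi carboalumination and a Horner–Wadsworth–Emmons olefination.
2. Epoxy aldehyde 13 ⇒ C2-symmetric (3S,6S)-3,6-bis(silyloxy)cyclohexa-1,4-diene-1,4-dimethanol 10, by monoacetylation of its two homotopic CH2OH groups and hydroxyl-directed epoxidation anti to both silyloxy groups.
3. Diene 10 ⇒ dimethyl succinylsuccinate 3, by double catalyst-controlled hydrogenation (both ring carbinols) and double selenoxide dehydrogenation.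
4. Enabling feature: in the 7-oxabicyclo[4.1.0]hept-3-ene core, C4(CH2OAc)–C5(OH)–C6(epoxide CH) and C1(bearing side-chain C1')–C2(OH)–C3(=CH) are the same branched C–C(O)–C unit twice, para to each other (latent twofold axis through the ring centre). The carbocycle is therefore the head-to-tail cyclodimer of methyl 4-chloroacetoacetate, closed by two C-alkylations that make C3–C4 and C1–C6 in one operation.
5. Ring order: six-membered carbocycle first (step 1), oxirane second (step 8).

Key step: step 1

Remark: the stereodescriptors of the SMILES are taken as given; they place the two ring hydroxyls cis to each other and anti to the epoxide oxygen, and make ring C2–OH and side-chain C1'–OH a 1,3-anti pair.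

**Route**

Step 1
Reactants: 1 methyl 4-chloro-3-oxobutanoate (two molecules)
Product: 3 dimethyl succinylsuccinate (dimethyl 2,5-dioxocyclohexane-1,4-dicarboxylate drawn as its bis-enol), via acyclic chloro diketo diester 2 (not isolated)
Conditions: NaOMe (1.05 equiv), MeOH, 0 → 25 °C; then AcOH
Reagents that add atoms: none
Why: Base-mediated head-to-tail cyclodimerisation: NaOMe forms the β-keto ester enolate of 1, which C-alkylates the highly SN2-reactive ClCH2–C(=O) carbon of a second molecule to give 2, and the second β-keto ester enolate of 2 then displaces the remaining chloride intramolecularly. The closest known reaction type is this very transformation, the technical preparation of dialkyl succinylsuccinates from 4-haloacetoacetic esters. The six-membered carbocycle is closed by a 6-exo-tet C-alkylation, and the two new C–C bonds each join an ester-bearing carbon to a ring CH2 (in the target, C4–C3 and C1–C6). No stereocentre survives the step, because both α-carbons are enolised in the planar, centrosymmetric bis-enol 3, so all stereochemistry is introduced from step 2 on. The selectivity needed is C- over O-alkylation and dimerisation over Favorskii, furanone or oligomer formation; it is secured by the soft doubly stabilised enolate, by each monomer having one nucleophilic and one electrophilic carbon (only the head-to-tail union can close a six-membered ring), and by precipitation of hydrogen-bonded 3 from methanol.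

Step 2
Reactants: 3 dimethyl succinylsuccinate
Product: 4 dimethyl (1S,2S,4S,5S)-2,5-dihydroxycyclohexane-1,4-dicarboxylate
Conditions: H2 (80 atm), RuBr2[(S)-BINAP] (1 mol%), CH2Cl2/MeOH, 50 °C
Reagents that add atoms: none
Why: Noyori asymmetric hydrogenation of a cyclic β-keto ester with dynamic kinetic resolution: each keto ester unit is reduced under catalyst control (the (S)-ligand should give the (S)-carbinol with the ester trans, as with 2-oxocycloalkanecarboxylates), so two like events should give the C2-symmetric cis-2,5-diol, while a mismatched event ends in the separable meso diastereomer.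

Step 3
Reactants: 4 dimethyl (1S,2S,4S,5S)-2,5-dihydroxycyclohexane-1,4-dicarboxylate
Product: 5 dimethyl (1S,2S,4S,5S)-2,5-bis(tert-butyldimethylsilyloxy)cyclohexane-1,4-dicarboxylate
Conditions: TBSOTf (2.4 equiv), 2,6-lutidine, CH2Cl2, 0 °C
Reagents that add atoms: tert-butyldimethylsilyl triflate, CC(C)(C)[Si](C)(C)OS(=O)(=O)C(F)(F)F
Why: Silyl ether formation at both secondary hydroxyls touches no stereocentre and installs the bulky groups that later shield one ring face.

Step 4
Reactants: 5 dimethyl (1S,2S,4S,5S)-2,5-bis(tert-butyldimethylsilyloxy)cyclohexane-1,4-dicarboxylate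
Product: 7 dimethyl (2S,5S)-2,5-bis(tert-butyldimethylsilyloxy)-1,4-bis(phenylselanyl)cyclohexane-1,4-dicarboxylate, via dilithium bis-enolate 6 (not isolated)
Conditions: LDA (2.4 equiv), THF, −78 °C; PhSeBr (2.6 equiv), −78 °C
Reagents that add atoms: phenylselenenyl bromide, Br[Se]c1ccccc1
Why: Ester enolate α-selenenylation, kept at −78 °C so that the β-silyloxy groups are not expelled; the configuration of the two selenium-bearing carbons does not matter because both become sp2 in step 5.

Step 5
Reactants: 7 dimethyl (2S,5S)-2,5-bis(tert-butyldimethylsilyloxy)-1,4-bis(phenylselanyl)cyclohexane-1,4-dicarboxylate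
Product: 9 dimethyl (3S,6S)-3,6-bis(tert-butyldimethylsilyloxy)cyclohexa-1,4-diene-1,4-dicarboxylate, via bis-selenoxide 8 (not isolated)
Conditions: H2O2 (30% aq.), pyridine, CH2Cl2, 0 °C → rt
Reagents that add atoms: none
Why: Selenoxide syn-elimination runs toward the ring CH2 and away from the silyloxy-bearing carbon (allylic ether rather than enol ether), which places both double bonds between an ester carbon and a former CH2 and leaves the two carbinol centres untouched in a C2-symmetric diene.

Step 6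
Reactants: 9 dimethyl (3S,6S)-3,6-bis(tert-butyldimethylsilyloxy)cyclohexa-1,4-diene-1,4-dicarboxylate
Product: 10 [(3S,6S)-3,6-bis(tert-butyldimethylsilyloxy)cyclohexa-1,4-diene-1,4-diyl]dimethanol
Conditions: iBu2AlH (5 equiv), CH2Cl2, −78 °C; Rochelle salt
Reagents that add atoms: none
Why: 1,2-Reduction of both conjugated esters to primary allylic alcohols by diisobutylaluminium hydride, with no stereocentre involved.

Step 7
Reactants: 10 [(3S,6S)-3,6-bis(tert-butyldimethylsilyloxy)cyclohexa-1,4-diene-1,4-diyl]dimethanol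
Product: 11 [(3S,6S)-3,6-bis(tert-butyldimethylsilyloxy)-4-(hydroxymethyl)cyclohexa-1,4-dien-1-yl]methyl acetate
Conditions: Ac2O (1.0 equiv), Et3N, DMAP (5 mol%), CH2Cl2, −40 → 0 °C
Reagents that add atoms: acetic anhydride, CC(=O)OC(C)=O
Why: Statistical monoacylation in which the twofold axis makes the two hydroxymethyl groups homotopic, so only one monoacetate can form and unreacted 10 is recovered for another pass.

Step 8
Reactants: 11 [(3S,6S)-3,6-bis(tert-butyldimethylsilyloxy)-4-(hydroxymethyl)cyclohexa-1,4-dien-1-yl]methyl acetate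
Product: 12 [(1S,2S,5R,6S)-2,5-bis(tert-butyldimethylsilyloxy)-1-(hydroxymethyl)-7-oxabicyclo[4.1.0]hept-3-en-4-yl]methyl acetate
Conditions: VO(acac)2 (5 mol%), tBuOOH (1.5 equiv), CH2Cl2, 0 °C → rt
Reagents that add atoms: tert-butyl hydroperoxide, CC(C)(C)OO
Why: Hydroxyl-directed vanadium-catalysed epoxidation acts only on the alkene that carries the free CH2OH (the acetoxymethyl alkene is left), and the oxygen should be delivered to the ring face opposite the two silyloxy groups, one of which flanks each alkene carbon, which sets both epoxide carbons.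

Step 9
Reactants: 12 [(1S,2S,5R,6S)-2,5-bis(tert-butyldimethylsilyloxy)-1-(hydroxymethyl)-7-oxabicyclo[4.1.0]hept-3-en-4-yl]methyl acetate
Product: 13 [(1S,2S,5R,6S)-2,5-bis(tert-butyldimethylsilyloxy)-1-formyl-7-oxabicyclo[4.1.0]hept-3-en-4-yl]methyl acetate
Conditions: Dess–Martin periodinane (1.3 equiv), NaHCO3, CH2Cl2, 0 °C → rt
Reagents that add atoms: none
Why: Dess–Martin oxidation of the primary alcohol under buffered conditions; the α-carbon is quaternary, so the aldehyde cannot epimerise, and epoxide and acetate are not affected.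

Step 10
Reactants: 14 prop-2-yn-1-ol
Product: 16 (E)-3-iodo-2-methylprop-2-en-1-ol, via alkenylalane 15 (not isolated)
Conditions: AlMe3 (3 equiv), Cp2ZrCl2 (0.25 equiv), CH2Cl2, 0 °C → rt; then I2, THF, −30 → 0 °C
Reagents that add atoms: trimethylaluminium, C[Al](C)C; iodine, II
Why: Negishi zirconium-catalysed carboalumination adds methyl and aluminium syn across the alkyne with aluminium at the terminal carbon, and iodinolysis with retention gives the (E)-iodide.

Step 11
Reactants: 16 (E)-3-iodo-2-methylprop-2-en-1-ol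
Product: 17 (E)-3-iodo-2-methylprop-2-enal
Conditions: MnO2 (15 equiv), CH2Cl2, rt
Reagents that add atoms: none
Why: Selective allylic oxidation with MnO2 keeps the alkene geometry; the volatile aldehyde is used directly.

Step 12
Reactants: 18 geranyl bromide; 19 triethyl phosphite
Product: 20 diethyl [(2E)-3,7-dimethylocta-2,6-dien-1-yl]phosphonate
Conditions: neat, 130 °C, bromoethane distilled off
Reagents that add atoms: none
Why: Michaelis–Arbuzov reaction by SN2 attack of phosphorus at the primary allylic carbon, with the (E)-trisubstituted alkene retained.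

Step 13
Reactants: 20 diethyl [(2E)-3,7-dimethylocta-2,6-dien-1-yl]phosphonate; 17 (E)-3-iodo-2-methylprop-2-enal
Product: 22 (1E,3E,5E)-1-iodo-2,6,10-trimethylundeca-1,3,5,9-tetraene, via lithiated phosphonate 21 (not isolated)
Conditions: LiN(SiMe3)2 (1.05 equiv), THF, −78 °C; then 17, −78 → 0 °C
Reagents that add atoms: none
Why: Horner–Wadsworth–Emmons olefination of an allylic phosphonate anion with an enal should give the new C3=C4 bond as the (E)-isomer while the existing alkenes keep their geometry.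

Step 14
Reactants: 13 [(1S,2S,5R,6S)-2,5-bis(tert-butyldimethylsilyloxy)-1-formyl-7-oxabicyclo[4.1.0]hept-3-en-4-yl]methyl acetate; 22 (1E,3E,5E)-1-iodo-2,6,10-trimethylundeca-1,3,5,9-tetraene
Product: 24 [(1S,2S,5R,6S)-2,5-bis(tert-butyldimethylsilyloxy)-1-[(2E,4E,6E)-1-hydroxy-3,7,11-trimethyldodeca-2,4,6,10-tetraenyl]-7-oxabicyclo[4.1.0]hept-3-en-4-yl]methyl acetate as both side-chain C1 epimers, via alkenylchromium dichloride 23 (not isolated)
Conditions: CrCl2 (4 equiv), NiCl2 (2 mol%), DMSO/THF, rt
Reagents that add atoms: none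
Why: Nozaki–Hiyama–Kishi coupling adds the alkenylchromium species chemoselectively to the aldehyde with retention of alkene geometry and tolerates acetate, epoxide and silyl ethers; the new carbinol centre is expected as an epimer mixture, which is of no consequence because step 15 removes it.

Step 15
Reactants: 24 epimeric side-chain alcohols
Product: 25 [(1S,2S,5R,6S)-2,5-bis(tert-butyldimethylsilyloxy)-1-[(2E,4E,6E)-3,7,11-trimethyldodeca-2,4,6,10-tetraenoyl]-7-oxabicyclo[4.1.0]hept-3-en-4-yl]methyl acetate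
Conditions: Dess–Martin periodinane (1.5 equiv), NaHCO3, CH2Cl2, 0 °C
Reagents that add atoms: none
Why: Dess–Martin oxidation converges both epimers on one epoxy tetraenyl ketone without touching the polyene or the epoxide.

Step 16
Reactants: 25 [(1S,2S,5R,6S)-2,5-bis(tert-butyldimethylsilyloxy)-1-[(2E,4E,6E)-3,7,11-trimethyldodeca-2,4,6,10-tetraenoyl]-7-oxabicyclo[4.1.0]hept-3-en-4-yl]methyl acetate
Product: 26 [(1R,2S,5R,6S)-2,5-dihydroxy-1-[(2E,4E,6E)-3,7,11-trimethyldodeca-2,4,6,10-tetraenoyl]-7-oxabicyclo[4.1.0]hept-3-en-4-yl]methyl acetate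
Conditions: HF·pyridine, pyridine, THF, 0 °C → rt
Reagents that add atoms: none
Why: Buffered fluoride desilylation frees both ring hydroxyls (the one β to the ketone is needed for step 17) and should leave epoxide, enone and acetate in place.

Step 17
Reactants: 26 [(1R,2S,5R,6S)-2,5-dihydroxy-1-[(2E,4E,6E)-3,7,11-trimethyldodeca-2,4,6,10-tetraenoyl]-7-oxabicyclo[4.1.0]hept-3-en-4-yl]methyl acetate
Product: 28 [(1R,2S,5R,6S)-2,5-dihydroxy-1-[(1S,2E,4E,6E)-1-hydroxy-3,7,11-trimethyldodeca-2,4,6,10-tetraenyl]-7-oxabicyclo[4.1.0]hept-3-en-4-yl]methyl acetate (CNP0106887.2), via alkoxydiacetoxyborohydride 27 (not isolated)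
Conditions: Me4NBH(OAc)3 (6 equiv), MeCN/AcOH (4:1), −40 → −20 °C
Reagents that add atoms: none
Why: Evans–Saksena hydroxyl-directed reduction, in which the ring C2 hydroxyl (β to the ketone and cis to the acyl group) exchanges onto boron and delivers hydride through a chair-like six-membered transition state with the tetraenyl group pseudo-equatorial, should give the 1,3-anti diol, that is the (1S) side-chain carbinol, while undirected enone and acetate are not reduced.

**Compound list**
1 | methyl 4-chloro-3-oxobutanoate | COC(=O)CC(=O)CCl | starting material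
2 | dimethyl 2-(2-chloroacetyl)-4-oxohexanedioate (racemic) | COC(=O)CC(=O)CC(C(=O)CCl)C(=O)OC | intermediate
3 | dimethyl succinylsuccinate (dimethyl 2,5-dioxocyclohexane-1,4-dicarboxylate, bis-enol form) | COC(=O)C1=C(O)CC(C(=O)OC)=C(O)C1 | intermediate
4 | dimethyl (1S,2S,4S,5S)-2,5-dihydroxycyclohexane-1,4-dicarboxylate | COC(=O)[C@H]1C[C@H](O)[C@@H](C(=O)OC)C[C@@H]1O | intermediate
5 | dimethyl (1S,2S,4S,5S)-2,5-bis(tert-butyldimethylsilyloxy)cyclohexane-1,4-dicarboxylate | COC(=O)[C@H]1C[C@H](O[Si](C)(C)C(C)(C)C)[C@@H](C(=O)OC)C[C@@H]1O[Si](C)(C)C(C)(C)C | intermediate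
6 | dilithium bis(ester enolate) of 5 | COC(O[Li])=C1C[C@H](O[Si](C)(C)C(C)(C)C)C(=C(OC)O[Li])C[C@@H]1O[Si](C)(C)C(C)(C)C | intermediate
7 | dimethyl (2S,5S)-2,5-bis(tert-butyldimethylsilyloxy)-1,4-bis(phenylselanyl)cyclohexane-1,4-dicarboxylate (C1 and C4 undefined) | COC(=O)C1([Se]c2ccccc2)C[C@H](O[Si](C)(C)C(C)(C)C)C(C(=O)OC)([Se]c2ccccc2)C[C@@H]1O[Si](C)(C)C(C)(C)C | intermediate
8 | bis-selenoxide of 7 | COC(=O)C1([Se](=O)c2ccccc2)C[C@H](O[Si](C)(C)C(C)(C)C)C(C(=O)OC)([Se](=O)c2ccccc2)C[C@@H]1O[Si](C)(C)C(C)(C)C | intermediate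
9 | dimethyl (3S,6S)-3,6-bis(tert-butyldimethylsilyloxy)cyclohexa-1,4-diene-1,4-dicarboxylate | COC(=O)C1=C[C@H](O[Si](C)(C)C(C)(C)C)C(C(=O)OC)=C[C@@H]1O[Si](C)(C)C(C)(C)C | intermediate
10 | [(3S,6S)-3,6-bis(tert-butyldimethylsilyloxy)cyclohexa-1,4-diene-1,4-diyl]dimethanol | OCC1=C[C@H](O[Si](C)(C)C(C)(C)C)C(CO)=C[C@@H]1O[Si](C)(C)C(C)(C)C | intermediate
11 | [(3S,6S)-3,6-bis(tert-butyldimethylsilyloxy)-4-(hydroxymethyl)cyclohexa-1,4-dien-1-yl]methyl acetate | CC(=O)OCC1=C[C@H](O[Si](C)(C)C(C)(C)C)C(CO)=C[C@@H]1O[Si](C)(C)C(C)(C)C | intermediate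
12 | [(1S,2S,5R,6S)-2,5-bis(tert-butyldimethylsilyloxy)-1-(hydroxymethyl)-7-oxabicyclo[4.1.0]hept-3-en-4-yl]methyl acetate (epoxide anti to both silyloxy groups) | CC(=O)OCC1=C[C@H](O[Si](C)(C)C(C)(C)C)[C@@]2(CO)O[C@H]2[C@@H]1O[Si](C)(C)C(C)(C)C | intermediate
13 | [(1S,2S,5R,6S)-2,5-bis(tert-butyldimethylsilyloxy)-1-formyl-7-oxabicyclo[4.1.0]hept-3-en-4-yl]methyl acetate | CC(=O)OCC1=C[C@H](O[Si](C)(C)C(C)(C)C)[C@@]2(C=O)O[C@H]2[C@@H]1O[Si](C)(C)C(C)(C)C | intermediate
14 | prop-2-yn-1-ol | C#CCO | starting material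
15 | dimethyl[(E)-3-(dimethylaluminiooxy)-2-methylprop-1-enyl]alane | C[Al](C)OC/C(C)=C/[Al](C)C | intermediate
16 | (E)-3-iodo-2-methylprop-2-en-1-ol | OC/C(C)=C/I | intermediate
17 | (E)-3-iodo-2-methylprop-2-enal | O=C/C(C)=C/I | intermediate
18 | geranyl bromide, (2E)-1-bromo-3,7-dimethylocta-2,6-diene | BrC/C=C(\C)CCC=C(C)C | starting material
19 | triethyl phosphite | CCOP(OCC)OCC | starting material
20 | diethyl [(2E)-3,7-dimethylocta-2,6-dien-1-yl]phosphonate | CCOP(=O)(OCC)C/C=C(\C)CCC=C(C)C | intermediate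
21 | α-lithio derivative of 20 | CCOP(=O)(OCC)C([Li])/C=C(\C)CCC=C(C)C | intermediate
22 | (1E,3E,5E)-1-iodo-2,6,10-trimethylundeca-1,3,5,9-tetraene | I/C=C(C)/C=C/C=C(\C)CCC=C(C)C | intermediate
23 | dichloro[(1E,3E,5E)-2,6,10-trimethylundeca-1,3,5,9-tetraenyl]chromium | Cl[Cr](Cl)/C=C(C)/C=C/C=C(\C)CCC=C(C)C | intermediate
24 | [(1S,2S,5R,6S)-2,5-bis(tert-butyldimethylsilyloxy)-1-[(2E,4E,6E)-1-hydroxy-3,7,11-trimethyldodeca-2,4,6,10-tetraenyl]-7-oxabicyclo[4.1.0]hept-3-en-4-yl]methyl acetate, both side-chain C1 epimers | CC(=O)OCC1=C[C@H](O[Si](C)(C)C(C)(C)C)[C@@]2(C(O)/C=C(C)/C=C/C=C(\C)CCC=C(C)C)O[C@H]2[C@@H]1O[Si](C)(C)C(C)(C)C | intermediate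
25 | [(1S,2S,5R,6S)-2,5-bis(tert-butyldimethylsilyloxy)-1-[(2E,4E,6E)-3,7,11-trimethyldodeca-2,4,6,10-tetraenoyl]-7-oxabicyclo[4.1.0]hept-3-en-4-yl]methyl acetate | CC(=O)OCC1=C[C@H](O[Si](C)(C)C(C)(C)C)[C@@]2(C(=O)/C=C(C)/C=C/C=C(\C)CCC=C(C)C)O[C@H]2[C@@H]1O[Si](C)(C)C(C)(C)C | intermediate
26 | [(1R,2S,5R,6S)-2,5-dihydroxy-1-[(2E,4E,6E)-3,7,11-trimethyldodeca-2,4,6,10-tetraenoyl]-7-oxabicyclo[4.1.0]hept-3-en-4-yl]methyl acetate | CC(=O)OCC1=C[C@H](O)[C@@]2(C(=O)/C=C(C)/C=C/C=C(\C)CCC=C(C)C)O[C@H]2[C@@H]1O | intermediate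
27 | tetramethylammonium diacetoxy(hydrido)borate bound through the ring C2 oxygen of 26 | CC(=O)OCC1=C[C@H](O[BH-](OC(C)=O)OC(C)=O)[C@@]2(C(=O)/C=C(C)/C=C/C=C(\C)CCC=C(C)C)O[C@H]2[C@@H]1O.C[N+](C)(C)C | intermediate
28 | [(1R,2S,5R,6S)-2,5-dihydroxy-1-[(1S,2E,4E,6E)-1-hydroxy-3,7,11-trimethyldodeca-2,4,6,10-tetraenyl]-7-oxabicyclo[4.1.0]hept-3-en-4-yl]methyl acetate | CC(=O)OCC1=C[C@H](O)[C@@]2([C@@H](O)/C=C(C)/C=C/C=C(\C)CCC=C(C)C)O[C@H]2[C@@H]1O | target

**Step count**
Total steps: 17. Longest linear sequence: 13 steps (steps 1–9 and 14–17); steps 10–13 make the side-chain iodide.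

**Three steps most likely to fail**

Step 2. What may go wrong: incomplete dynamic kinetic resolution or weak catalyst control on the strongly enolised bis(β-keto ester), or dehydrogenation of 3 to the aromatic hydroquinone diester. The fallback sets out from 3 and comes back at 7. Reduction of 3 with a Prelog-selective ketoreductase (NADPH, glucose dehydrogenase recycling) or fermenting baker's yeast should give the (S)-carbinols as the cis-hydroxy esters, dimethyl (1R,2S,4R,5S)-2,5-dihydroxycyclohexane-1,4-dicarboxylate F1. Silylation as in step 3 should give dimethyl (1R,2S,4R,5S)-2,5-bis(tert-butyldimethylsilyloxy)cyclohexane-1,4-dicarboxylate F2, and the selenenylation conditions of step 4 then lead to 7, whose ester-bearing carbons carry no defined configuration.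

Step 4. What may go wrong: expulsion of silanolate from the β-silyloxy ester enolates (E1cB) followed by aromatisation, or incomplete formation of the second enolate. The fallback sets out from 4 and comes back at 7. The free diol 4 is converted with excess LDA (4.5 equiv, THF, −78 → −40 °C) into its bis(alkoxide) bis(enolate), whose alkoxide oxygens cannot leave, and PhSeBr should give dimethyl (2S,5S)-2,5-dihydroxy-1,4-bis(phenylselanyl)cyclohexane-1,4-dicarboxylate F3. Silylation (TBSOTf, 2,6-lutidine) then returns to 7.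

Step 17. What may go wrong: poor facial selectivity of the internal hydride delivery if the bicyclic core does not allow the chair-like transition state, or acid-promoted ionisation of the trienyl carbinol and epoxide opening in the acetic acid medium. The fallback sets out from 25 and comes back at 28. The still silylated ketone 25 is reduced with K[sBu3BH] (THF, −78 °C) under Felkin–Anh control, with hydride anti to the epoxide C–O bond and the tetraenyl group turned toward the epoxide CH and away from the silyloxy-bearing carbon. This should give [(1S,2S,5R,6S)-2,5-bis(tert-butyldimethylsilyloxy)-1-[(1S,2E,4E,6E)-1-hydroxy-3,7,11-trimethyldodeca-2,4,6,10-tetraenyl]-7-oxabicyclo[4.1.0]hept-3-en-4-yl]methyl acetate F4, and HF·pyridine/pyridine in THF then gives 28.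

**Further compounds**
F1 | step 2 | dimethyl (1R,2S,4R,5S)-2,5-dihydroxycyclohexane-1,4-dicarboxylate | COC(=O)[C@@H]1C[C@H](O)[C@H](C(=O)OC)C[C@@H]1O
F2 | step 2 | dimethyl (1R,2S,4R,5S)-2,5-bis(tert-butyldimethylsilyloxy)cyclohexane-1,4-dicarboxylate | COC(=O)[C@@H]1C[C@H](O[Si](C)(C)C(C)(C)C)[C@H](C(=O)OC)C[C@@H]1O[Si](C)(C)C(C)(C)C
F3 | step 4 | dimethyl (2S,5S)-2,5-dihydroxy-1,4-bis(phenylselanyl)cyclohexane-1,4-dicarboxylate | COC(=O)C1([Se]c2ccccc2)C[C@H](O)C(C(=O)OC)([Se]c2ccccc2)C[C@@H]1O
F4 | step 17 | [(1S,2S,5R,6S)-2,5-bis(tert-butyldimethylsilyloxy)-1-[(1S,2E,4E,6E)-1-hydroxy-3,7,11-trimethyldodeca-2,4,6,10-tetraenyl]-7-oxabicyclo[4.1.0]hept-3-en-4-yl]methyl acetate | CC(=O)OCC1=C[C@H](O[Si](C)(C)C(C)(C)C)[C@@]2([C@@H](O)/C=C(C)/C=C/C=C(\C)CCC=C(C)C)O[C@H]2[C@@H]1O[Si](C)(C)C(C)(C)C
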